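**Strategy.** Ring A (the 3-hydroxy-β-ring, C1–C6, carotenoid numbering) is cut at C2–C3 and C4–C5: its C2H2–C3H(OH)–C4H2 unit is the retron of a vinylboron conjunctive coupling. In one operation a boron-bound vinyl group (C3=C4) is inserted between C2 of a neopentyl nitrile boronate and a vinyl electrophile (C5, C18), and the ligand sets C3. The precursor is an acyclic β-boryl nitrile ate complex. Radical addition of C5 to the nitrile carbon (C6) then closes ring A, and a carbonyl-ene reaction of the derived exocyclic methylene builds C7–C8 and the C5=C6 bond. Two Wittig couplings (C15 + C10 + C15) finish siphonaxanthin.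

Key step: step 2

Assumption: the target is all-E (3R,3'R,6'R)-siphonaxanthin, and (R)-α-ionone is bought as the single enantiomer.

**Step 1**
Reactants: 1 isobutyronitrile; 2 2-(iodomethyl)-4,4,5,5-tetramethyl-1,3,2-dioxaborolane
Product: 3 2,2-dimethyl-3-(4,4,5,5-tetramethyl-1,3,2-dioxaborolan-2-yl)propanenitrile
Conditions: LiN(iPr)2, THF, −78 °C; then 2, −78 °C to rt
Reagents that add atoms: none
Why: Alkylation of the lithiated nitrile with the (iodomethyl)boronate (boron ate formation and 1,2-shift with loss of iodide, a Matteson-type homologation) should give the β-boryl nitrile and builds the quaternary C1 next to C2 without any stereocentre.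

**Step 2**
Reactants: 3 2,2-dimethyl-3-(4,4,5,5-tetramethyl-1,3,2-dioxaborolan-2-yl)propanenitrile; 4 vinylmagnesium bromide; 5 vinyl bromide
Product: 8 (4R)-4-hydroxy-2,2-dimethylhept-6-enenitrile, via vinylboron ate complex 6 (not isolated), via homoallylic boronate 7 (not isolated)
Conditions: CH2=CHMgBr, NaOTf, THF, 0 °C to rt; Pd(OAc)2 (2 mol %), (S,S)-1,1'-bis[bis(4-methoxy-3,5-dimethylphenyl)phosphino]-2,2'-bis[(R)-α-(dimethylamino)benzyl]ferrocene (2.4 mol %), CH2=CHBr, THF/DMSO, 40 °C; then NaOH, H2O2, 0 °C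
Reagents that add atoms: hydrogen peroxide (OO)
Why: Vinylmagnesium bromide adds to boron of 3 to give the four-coordinate vinyl(alkyl)boronate 6, vinyl bromide adds oxidatively to zerovalent palladium, and the cationic divalent vinylpalladium (bromide is removed as NaBr by NaOTf) binds the boron-bound vinyl group and triggers a 1,2-shift of the CH2C(CH3)2CN group from boron to the α-carbon (C2–C3 bond) anti to palladium while palladium bonds to C4; reductive elimination then forms the C4–C5 bond and frees the catalyst. The closest known reaction type is the palladium-catalysed enantioselective conjunctive cross-coupling of Grignard-derived vinylboron ate complexes with C(sp2) halides, here applied to a nitrile-bearing primary alkyl boronate. No ring is closed in this step. The only new stereocentre, C3, is set by the chiral bisphosphine, which selects the face of the vinyl group that binds palladium, and oxidation of the C–B bond proceeds with retention; the sense of induction for this ligand enantiomer is not established here, so if the first run shows the 4S alcohol the mirror-image ligand is used. The step needs the conjunctive pathway to win over direct vinyl transfer to palladium and over Grignard addition to the nitrile: the chelating bisphosphine disfavours transmetalation, and the tertiary nitrile is hindered while ate formation at boron is fast.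

**Step 3**
Reactants: 8 (4R)-4-hydroxy-2,2-dimethylhept-6-enenitrile
Product: 9 (4R)-4-{[tert-butyl(dimethyl)silyl]oxy}-2,2-dimethylhept-6-enenitrile
Conditions: TBSCl, imidazole, DMF, rt
Reagents that add atoms: tert-butyldimethylsilyl chloride (CC(C)(C)[Si](C)(C)Cl)
Why: Standard silylation of the secondary alcohol, which leaves the stereocentre untouched.

**Step 4**
Reactants: 9 (4R)-4-{[tert-butyl(dimethyl)silyl]oxy}-2,2-dimethylhept-6-enenitrile
Product: 11 (4R)-4-{[tert-butyl(dimethyl)silyl]oxy}-2,2,6-trimethylcyclohexan-1-one (C6 epimers), via cyclic ketimine 10 (not isolated)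
Conditions: Fe(acac)3 (cat.), PhSiH3, EtOH, 60 °C; then aq. NH4Cl
Reagents that add atoms: water (O)
Why: Hydrogen-atom transfer from an iron hydride to the terminal alkene should give the secondary C5 radical, which adds 6-exo-dig to the nitrile carbon (helped by the gem-dimethyl group) to an imine that hydrolyses to the ketone, a known HAT-initiated alkene–nitrile cyclisation; the methyl-bearing stereocentre forms as a mixture and is erased in step 9.

**Step 5**
Reactants: 11 (4R)-4-{[tert-butyl(dimethyl)silyl]oxy}-2,2,6-trimethylcyclohexan-1-one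
Product: 12 tert-butyldimethyl{[(1R)-3,3,5-trimethyl-4-methylidenecyclohexyl]oxy}silane (C5 epimers)
Conditions: Ph3PCH3Br, KOtBu, toluene, reflux
Reagents that add atoms: methyltriphenylphosphonium bromide (C[P+](c1ccccc1)(c1ccccc1)c1ccccc1.[Br-])
Why: Wittig methylenation under forcing potassium tert-butoxide conditions should convert the hindered ketone into the exocyclic alkene (C7); epimerisation next to the carbonyl is of no consequence.

**Step 6**
Reactants: 13 2-methylidenepropane-1,3-diol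
Product: 14 2-({[tert-butyl(dimethyl)silyl]oxy}methyl)prop-2-en-1-ol
Conditions: NaH (1.0 equiv), THF, 0 °C; then TBSCl
Reagents that add atoms: tert-butyldimethylsilyl chloride (CC(C)(C)[Si](C)(C)Cl)
Why: Monosilylation of the symmetric diol through its monosodium alkoxide should stop at the mono-ether.

**Step 7**
Reactants: 14 2-({[tert-butyl(dimethyl)silyl]oxy}methyl)prop-2-en-1-ol
Product: 15 2-({[tert-butyl(dimethyl)silyl]oxy}methyl)prop-2-enal
Conditions: MnO2, CH2Cl2, rt
Reagents that add atoms: none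
Why: MnO2 oxidises the allylic alcohol selectively to the enal and leaves the silyl ether alone.

**Step 8**
Reactants: 15 2-({[tert-butyl(dimethyl)silyl]oxy}methyl)prop-2-enal; 16 (Z)-1,4-dichlorobut-2-ene
Product: 17 (2E)-2-({[tert-butyl(dimethyl)silyl]oxy}methyl)-4-chlorobut-2-enal
Conditions: second-generation Hoveyda–Grubbs catalyst (5 mol %), CH2Cl2, 40 °C
Reagents that add atoms: none
Why: Olefin cross-metathesis of the 2-substituted acrolein with the allylic chloride should give the trisubstituted enal as the E isomer (CHO trans to CH2Cl) under thermodynamic control, as in cross-metatheses of methacrolein.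

**Step 9**
Reactants: 12 tert-butyldimethyl{[(1R)-3,3,5-trimethyl-4-methylidenecyclohexyl]oxy}silane; 17 (2E)-2-({[tert-butyl(dimethyl)silyl]oxy}methyl)-4-chlorobut-2-enal
Product: 18 (3E)-1-[(4R)-4-{[tert-butyl(dimethyl)silyl]oxy}-2,6,6-trimethylcyclohex-1-en-1-yl]-3-({[tert-butyl(dimethyl)silyl]oxy}methyl)-5-chloropent-3-en-2-ol (C2 epimers)
Conditions: Me2AlCl (2 equiv), CH2Cl2, −78 to −20 °C
Reagents that add atoms: none
Why: In this Lewis-acid-promoted carbonyl-ene reaction the aldehyde carbon (C8) bonds to the terminal methylene carbon (C7) while the only allylic hydrogen (on C5, since C1 is quaternary) moves to oxygen, so the double bond shifts to C5=C6; the C8 carbinol forms as a mixture that step 10 oxidises away.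

**Step 10**
Reactants: 18 (3E)-1-[(4R)-4-{[tert-butyl(dimethyl)silyl]oxy}-2,6,6-trimethylcyclohex-1-en-1-yl]-3-({[tert-butyl(dimethyl)silyl]oxy}methyl)-5-chloropent-3-en-2-ol
Product: 19 (3E)-1-[(4R)-4-{[tert-butyl(dimethyl)silyl]oxy}-2,6,6-trimethylcyclohex-1-en-1-yl]-3-({[tert-butyl(dimethyl)silyl]oxy}methyl)-5-chloropent-3-en-2-one
Conditions: Dess–Martin periodinane, CH2Cl2, 0 °C to rt
Reagents that add atoms: none
Why: Dess–Martin oxidation of the secondary allylic alcohol gives the C8 ketone under non-basic conditions that should leave the β,γ-double bond in place.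

**Step 11**
Reactants: 19 (3E)-1-[(4R)-4-{[tert-butyl(dimethyl)silyl]oxy}-2,6,6-trimethylcyclohex-1-en-1-yl]-3-({[tert-butyl(dimethyl)silyl]oxy}methyl)-5-chloropent-3-en-2-one
Product: 20 [(2E)-5-[(4R)-4-{[tert-butyl(dimethyl)silyl]oxy}-2,6,6-trimethylcyclohex-1-en-1-yl]-3-({[tert-butyl(dimethyl)silyl]oxy}methyl)-4-oxopent-2-en-1-yl]triphenylphosphonium chloride
Conditions: PPh3, MeCN, 40 °C
Reagents that add atoms: triphenylphosphine (c1ccc(cc1)P(c1ccccc1)c1ccccc1)
Why: SN2 displacement of the primary allylic chloride by triphenylphosphine (Wittig salt formation) places phosphorus on C11.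

**Step 12**
Reactants: 21 (R)-α-ionone; 22 triethyl phosphonoacetate
Product: 23 ethyl (2E,4E)-3-methyl-5-[(1R)-2,6,6-trimethylcyclohex-2-en-1-yl]penta-2,4-dienoate
Conditions: NaH, THF, 0 °C to reflux
Reagents that add atoms: none
Why: Horner–Wadsworth–Emmons olefination of the methyl ketone should give mainly the 9'E ester (the minor Z isomer is removed by chromatography) without touching C6'.

**Step 13**
Reactants: 23 ethyl (2E,4E)-3-methyl-5-[(1R)-2,6,6-trimethylcyclohex-2-en-1-yl]penta-2,4-dienoate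
Product: 24 ethyl (2E,4E)-3-methyl-5-[(1R)-2,6,6-trimethyl-4-oxocyclohex-2-en-1-yl]penta-2,4-dienoate
Conditions: t-BuOOH, CuI (cat.), MeCN, 50 °C
Reagents that add atoms: tert-butyl hydroperoxide (CC(C)(C)OO)
Why: Copper-catalysed allylic oxidation with tert-butyl hydroperoxide converts the ring allylic CH2 (C3') into the enone, as known for α-ionone derivatives; neutral conditions avoid epimerisation at C6'.

**Step 14**
Reactants: 24 ethyl (2E,4E)-3-methyl-5-[(1R)-2,6,6-trimethyl-4-oxocyclohex-2-en-1-yl]penta-2,4-dienoate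
Product: 25 ethyl (2E,4E)-5-[(1R,4R)-4-hydroxy-2,6,6-trimethylcyclohex-2-en-1-yl]-3-methylpenta-2,4-dienoate
Conditions: (S)-Me-CBS oxazaborolidine (0.2 equiv), BH3·SMe2, THF, −30 °C; MeOH quench
Reagents that add atoms: none
Why: In this Corey–Bakshi–Shibata reduction the oxazaborolidine delivers hydride to the ketone face that gives the 3'R alcohol (ring alkene as the large group), setting C3' trans to the C6' side chain by catalyst control and without 1,4-reduction.

**Step 15**
Reactants: 25 ethyl (2E,4E)-5-[(1R,4R)-4-hydroxy-2,6,6-trimethylcyclohex-2-en-1-yl]-3-methylpenta-2,4-dienoate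
Product: 26 ethyl (2E,4E)-5-[(1R,4R)-4-{[tert-butyl(dimethyl)silyl]oxy}-2,6,6-trimethylcyclohex-2-en-1-yl]-3-methylpenta-2,4-dienoate
Conditions: TBSCl, imidazole, DMF, rt
Reagents that add atoms: tert-butyldimethylsilyl chloride (CC(C)(C)[Si](C)(C)Cl)
Why: Standard silylation protects the acid-sensitive allylic alcohol for the remaining steps.

**Step 16**
Reactants: 26 ethyl (2E,4E)-5-[(1R,4R)-4-{[tert-butyl(dimethyl)silyl]oxy}-2,6,6-trimethylcyclohex-2-en-1-yl]-3-methylpenta-2,4-dienoate
Product: 27 (2E,4E)-5-[(1R,4R)-4-{[tert-butyl(dimethyl)silyl]oxy}-2,6,6-trimethylcyclohex-2-en-1-yl]-3-methylpenta-2,4-dien-1-ol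
Conditions: iBu2AlH (2.2 equiv), CH2Cl2, −78 °C; Rochelle salt work-up
Reagents that add atoms: none
Why: 1,2-Reduction of the dienoate by diisobutylaluminium hydride gives the primary allylic alcohol with the diene geometry intact.

**Step 17**
Reactants: 27 (2E,4E)-5-[(1R,4R)-4-{[tert-butyl(dimethyl)silyl]oxy}-2,6,6-trimethylcyclohex-2-en-1-yl]-3-methylpenta-2,4-dien-1-ol
Product: 29 {(2E,4E)-5-[(1R,4R)-4-{[tert-butyl(dimethyl)silyl]oxy}-2,6,6-trimethylcyclohex-2-en-1-yl]-3-methylpenta-2,4-dien-1-yl}triphenylphosphonium bromide, via allylic bromide 28 (not isolated)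
Conditions: CBr4, PPh3 (2.2 equiv), CH2Cl2, 0 °C to rt
Reagents that add atoms: carbon tetrabromide (BrC(Br)(Br)Br); triphenylphosphine (c1ccc(cc1)P(c1ccccc1)c1ccccc1)
Why: Appel bromination of the primary alcohol followed by quaternisation of the excess phosphine gives the C15 Wittig salt under neutral conditions that spare the allylic silyl ether.

**Step 18**
Reactants: 29 the C15 phosphonium bromide; 30 (2E,4E,6E)-2,7-dimethylocta-2,4,6-trienedial
Product: 31 (2E,4E,6E,8E,10E,12E)-13-[(1R,4R)-4-{[tert-butyl(dimethyl)silyl]oxy}-2,6,6-trimethylcyclohex-2-en-1-yl]-2,7,11-trimethyltrideca-2,4,6,8,10,12-hexaenal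
Conditions: NaOMe, MeOH/CH2Cl2, 0 °C to rt; 30 in excess (3 equiv)
Reagents that add atoms: none
Why: Wittig olefination of one aldehyde of the dial (used in excess) forms the C11'=C12' bond; any Z isomer is expected to equilibrate to E on warming, as is usual for disubstituted polyene bonds.

**Step 19**
Reactants: 20 the C15 phosphonium chloride of the keto half; 31 the C25 aldehyde
Product: 32 3,19,3'-tris-O-(tert-butyldimethylsilyl)siphonaxanthin
Conditions: 1,2-epoxybutane, EtOH, 70 °C (sealed tube)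
Reagents that add atoms: none
Why: Wittig olefination with the enone-stabilised ylide, generated under base-free epoxide conditions as for vinylogous ester Wittig salts, should form the C11=C12 bond E-selectively, and only the phosphonium CH2 is deprotonated because the C7 protons are far less acidic.

**Step 20**
Reactants: 32 3,19,3'-tris-O-(tert-butyldimethylsilyl)siphonaxanthin
Product: 33 siphonaxanthin (CNP0183826.2)
Conditions: HF·pyridine, pyridine, THF, 0 °C to rt
Reagents that add atoms: none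
Why: Buffered fluoride cleaves the three silyl ethers without ionising the allylic C3' alcohol or isomerising the β,γ-unsaturated ketone.

**Compound list**

1 | isobutyronitrile | CC(C)C#N | starting material
2 | 2-(iodomethyl)-4,4,5,5-tetramethyl-1,3,2-dioxaborolane | ICB1OC(C)(C)C(C)(C)O1 | starting material
3 | 2,2-dimethyl-3-(4,4,5,5-tetramethyl-1,3,2-dioxaborolan-2-yl)propanenitrile | N#CC(C)(C)CB1OC(C)(C)C(C)(C)O1 | intermediate
4 | vinylmagnesium bromide | C=C[Mg]Br | starting material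
5 | vinyl bromide | C=CBr | starting material
6 | sodium (2-cyano-2-methylpropyl)(ethenyl)(pinacolato)borate | [Na+].C=C[B-]1(CC(C)(C)C#N)OC(C)(C)C(C)(C)O1 | intermediate
7 | (4R)-2,2-dimethyl-4-(4,4,5,5-tetramethyl-1,3,2-dioxaborolan-2-yl)hept-6-enenitrile | C=CC[C@@H](B1OC(C)(C)C(C)(C)O1)CC(C)(C)C#N | intermediate
8 | (4R)-4-hydroxy-2,2-dimethylhept-6-enenitrile | C=CC[C@@H](O)CC(C)(C)C#N | intermediate
9 | (4R)-4-{[tert-butyl(dimethyl)silyl]oxy}-2,2-dimethylhept-6-enenitrile | C=CC[C@@H](O[Si](C)(C)C(C)(C)C)CC(C)(C)C#N | intermediate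
10 | (4R)-4-{[tert-butyl(dimethyl)silyl]oxy}-2,2,6-trimethylcyclohexan-1-imine (C6 epimers) | CC1C[C@@H](O[Si](C)(C)C(C)(C)C)CC(C)(C)C1=N | intermediate
11 | (4R)-4-{[tert-butyl(dimethyl)silyl]oxy}-2,2,6-trimethylcyclohexan-1-one (C6 epimers) | CC1C[C@@H](O[Si](C)(C)C(C)(C)C)CC(C)(C)C1=O | intermediate
12 | tert-butyldimethyl{[(1R)-3,3,5-trimethyl-4-methylidenecyclohexyl]oxy}silane (C5 epimers) | C=C1C(C)C[C@@H](O[Si](C)(C)C(C)(C)C)CC1(C)C | intermediate
13 | 2-methylidenepropane-1,3-diol | C=C(CO)CO | starting material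
14 | 2-({[tert-butyl(dimethyl)silyl]oxy}methyl)prop-2-en-1-ol | C=C(CO)CO[Si](C)(C)C(C)(C)C | intermediate
15 | 2-({[tert-butyl(dimethyl)silyl]oxy}methyl)prop-2-enal | C=C(C=O)CO[Si](C)(C)C(C)(C)C | intermediate
16 | (Z)-1,4-dichlorobut-2-ene | ClC/C=C\CCl | starting material
17 | (2E)-2-({[tert-butyl(dimethyl)silyl]oxy}methyl)-4-chlorobut-2-enal | O=C/C(CO[Si](C)(C)C(C)(C)C)=C/CCl | intermediate
18 | (3E)-1-[(4R)-4-{[tert-butyl(dimethyl)silyl]oxy}-2,6,6-trimethylcyclohex-1-en-1-yl]-3-({[tert-butyl(dimethyl)silyl]oxy}methyl)-5-chloropent-3-en-2-ol (C2 epimers) | ClC/C=C(\CO[Si](C)(C)C(C)(C)C)C(O)CC1=C(C)C[C@@H](O[Si](C)(C)C(C)(C)C)CC1(C)C | intermediate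
19 | (3E)-1-[(4R)-4-{[tert-butyl(dimethyl)silyl]oxy}-2,6,6-trimethylcyclohex-1-en-1-yl]-3-({[tert-butyl(dimethyl)silyl]oxy}methyl)-5-chloropent-3-en-2-one | ClC/C=C(\CO[Si](C)(C)C(C)(C)C)C(=O)CC1=C(C)C[C@@H](O[Si](C)(C)C(C)(C)C)CC1(C)C | intermediate
20 | [(2E)-5-[(4R)-4-{[tert-butyl(dimethyl)silyl]oxy}-2,6,6-trimethylcyclohex-1-en-1-yl]-3-({[tert-butyl(dimethyl)silyl]oxy}methyl)-4-oxopent-2-en-1-yl]triphenylphosphonium chloride | [Cl-].c1ccccc1[P+](c1ccccc1)(c1ccccc1)C/C=C(\CO[Si](C)(C)C(C)(C)C)C(=O)CC1=C(C)C[C@@H](O[Si](C)(C)C(C)(C)C)CC1(C)C | intermediate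
21 | (R)-α-ionone, (3E)-4-[(1R)-2,6,6-trimethylcyclohex-2-en-1-yl]but-3-en-2-one | CC1=CCCC(C)(C)[C@H]1/C=C/C(C)=O | starting material
22 | triethyl phosphonoacetate | CCOC(=O)CP(=O)(OCC)OCC | starting material
23 | ethyl (2E,4E)-3-methyl-5-[(1R)-2,6,6-trimethylcyclohex-2-en-1-yl]penta-2,4-dienoate | CC1=CCCC(C)(C)[C@H]1/C=C/C(C)=C/C(=O)OCC | intermediate
24 | ethyl (2E,4E)-3-methyl-5-[(1R)-2,6,6-trimethyl-4-oxocyclohex-2-en-1-yl]penta-2,4-dienoate | CC1=CC(=O)CC(C)(C)[C@H]1/C=C/C(C)=C/C(=O)OCC | intermediate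
25 | ethyl (2E,4E)-5-[(1R,4R)-4-hydroxy-2,6,6-trimethylcyclohex-2-en-1-yl]-3-methylpenta-2,4-dienoate | CC1=C[C@H](O)CC(C)(C)[C@H]1/C=C/C(C)=C/C(=O)OCC | intermediate
26 | ethyl (2E,4E)-5-[(1R,4R)-4-{[tert-butyl(dimethyl)silyl]oxy}-2,6,6-trimethylcyclohex-2-en-1-yl]-3-methylpenta-2,4-dienoate | CC1=C[C@H](O[Si](C)(C)C(C)(C)C)CC(C)(C)[C@H]1/C=C/C(C)=C/C(=O)OCC | intermediate
27 | (2E,4E)-5-[(1R,4R)-4-{[tert-butyl(dimethyl)silyl]oxy}-2,6,6-trimethylcyclohex-2-en-1-yl]-3-methylpenta-2,4-dien-1-ol | CC1=C[C@H](O[Si](C)(C)C(C)(C)C)CC(C)(C)[C@H]1/C=C/C(C)=C/CO | intermediate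
28 | {[(1R,4R)-4-[(1E,3E)-5-bromo-3-methylpenta-1,3-dien-1-yl]-3,5,5-trimethylcyclohex-2-en-1-yl]oxy}(tert-butyl)dimethylsilane | CC1=C[C@H](O[Si](C)(C)C(C)(C)C)CC(C)(C)[C@H]1/C=C/C(C)=C/CBr | intermediate
29 | {(2E,4E)-5-[(1R,4R)-4-{[tert-butyl(dimethyl)silyl]oxy}-2,6,6-trimethylcyclohex-2-en-1-yl]-3-methylpenta-2,4-dien-1-yl}triphenylphosphonium bromide | [Br-].CC1=C[C@H](O[Si](C)(C)C(C)(C)C)CC(C)(C)[C@H]1/C=C/C(C)=C/C[P+](c1ccccc1)(c1ccccc1)c1ccccc1 | intermediate
30 | (2E,4E,6E)-2,7-dimethylocta-2,4,6-trienedial | O=C/C(C)=C/C=C/C=C(C)/C=O | starting material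
31 | (2E,4E,6E,8E,10E,12E)-13-[(1R,4R)-4-{[tert-butyl(dimethyl)silyl]oxy}-2,6,6-trimethylcyclohex-2-en-1-yl]-2,7,11-trimethyltrideca-2,4,6,8,10,12-hexaenal | CC1=C[C@H](O[Si](C)(C)C(C)(C)C)CC(C)(C)[C@H]1/C=C/C(C)=C/C=C/C(C)=C/C=C/C=C(C)/C=O | intermediate
32 | 3,19,3'-tris-O-(tert-butyldimethylsilyl)siphonaxanthin | CC1=C[C@H](O[Si](C)(C)C(C)(C)C)CC(C)(C)[C@H]1/C=C/C(C)=C/C=C/C(C)=C/C=C/C=C(C)/C=C/C=C(\CO[Si](C)(C)C(C)(C)C)C(=O)CC1=C(C)C[C@@H](O[Si](C)(C)C(C)(C)C)CC1(C)C | intermediate
33 | siphonaxanthin, (3R,3'R,6'R)-3,19,3'-trihydroxy-7,8-dihydro-β,ε-caroten-8-one | CC1=C[C@H](O)CC(C)(C)[C@H]1/C=C/C(C)=C/C=C/C(C)=C/C=C/C=C(C)/C=C/C=C(\CO)C(=O)CC1=C(C)C[C@@H](O)CC1(C)C | target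

**Summary**

Total step count: 20. Longest linear sequence: 10 steps (steps 1–5, 9–11, 19, 20).

Steps most likely to fail:

1. **Step 9 (carbonyl-ene reaction).** The Lewis-acid-activated enal may be attacked at its β-carbon instead of the carbonyl carbon, or the developing cation at C6 may trigger methyl migration or chloride capture before the hydrogen is transferred. The fallback sets out from 12 and comes back at 19. Compound 12 would be treated with paraformaldehyde and Me2AlCl, the most reliable enophile for such alkenes, to give 2-[(4R)-4-{[tert-butyl(dimethyl)silyl]oxy}-2,6,6-trimethylcyclohex-1-en-1-yl]ethanol F1. Dess–Martin oxidation gives 2-[(4R)-4-{[tert-butyl(dimethyl)silyl]oxy}-2,6,6-trimethylcyclohex-1-en-1-yl]acetaldehyde F2. Addition of the alkenylcerium reagent made from tert-butyl[(2-bromoprop-2-en-1-yl)oxy]dimethylsilane, t-BuLi and CeCl3 gives 1-[(4R)-4-{[tert-butyl(dimethyl)silyl]oxy}-2,6,6-trimethylcyclohex-1-en-1-yl]-3-({[tert-butyl(dimethyl)silyl]oxy}methyl)but-3-en-2-ol F3. A second Dess–Martin oxidation gives 1-[(4R)-4-{[tert-butyl(dimethyl)silyl]oxy}-2,6,6-trimethylcyclohex-1-en-1-yl]-3-({[tert-butyl(dimethyl)silyl]oxy}methyl)but-3-en-2-one F4, and cross-metathesis of F4 with 16 (second-generation Hoveyda–Grubbs catalyst) delivers 19.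

2. **Step 4 (radical ring closure onto the nitrile).** The secondary radical may be reduced (net hydrogenation of the alkene) faster than it adds to the hindered nitrile. The fallback sets out from 9 and comes back at 11, closing the ring by a polar instead of a radical addition. Mukaiyama hydration of 9 (Co(acac)2, PhSiH3, O2) would give (4S)-4-{[tert-butyl(dimethyl)silyl]oxy}-6-hydroxy-2,2-dimethylheptanenitrile F5 as a mixture at C6. Appel iodination (I2, PPh3, imidazole) gives (4S)-4-{[tert-butyl(dimethyl)silyl]oxy}-6-iodo-2,2-dimethylheptanenitrile F6. Iodine–lithium exchange with t-BuLi in Et2O at −78 °C and anionic 6-exo addition of the alkyllithium to the nitrile (which has no α-hydrogen) leads through imine 10 to ketone 11 on aqueous work-up.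

3. **Step 14 (CBS reduction).** Facial selectivity may be poor if catalyst control is opposed by the bias of the ring substituents. The fallback sets out from 24 and comes back at 25. Luche reduction (NaBH4, CeCl3·7H2O, MeOH) would give 25 together with its epimer ethyl (2E,4E)-5-[(1R,4S)-4-hydroxy-2,6,6-trimethylcyclohex-2-en-1-yl]-3-methylpenta-2,4-dienoate F7, which are separated. F7 is inverted by a Mitsunobu reaction (4-nitrobenzoic acid, PPh3, diisopropyl azodicarboxylate) to ethyl (2E,4E)-3-methyl-5-[(1R,4R)-4-(4-nitrobenzoyloxy)-2,6,6-trimethylcyclohex-2-en-1-yl]penta-2,4-dienoate F8, and ethanolysis (K2CO3, EtOH) returns 25.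

**Further compounds**

F1 | step 9 | 2-[(4R)-4-{[tert-butyl(dimethyl)silyl]oxy}-2,6,6-trimethylcyclohex-1-en-1-yl]ethanol | OCCC1=C(C)C[C@@H](O[Si](C)(C)C(C)(C)C)CC1(C)C
F2 | step 9 | 2-[(4R)-4-{[tert-butyl(dimethyl)silyl]oxy}-2,6,6-trimethylcyclohex-1-en-1-yl]acetaldehyde | O=CCC1=C(C)C[C@@H](O[Si](C)(C)C(C)(C)C)CC1(C)C
F3 | step 9 | 1-[(4R)-4-{[tert-butyl(dimethyl)silyl]oxy}-2,6,6-trimethylcyclohex-1-en-1-yl]-3-({[tert-butyl(dimethyl)silyl]oxy}methyl)but-3-en-2-ol | C=C(CO[Si](C)(C)C(C)(C)C)C(O)CC1=C(C)C[C@@H](O[Si](C)(C)C(C)(C)C)CC1(C)C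
F4 | step 9 | 1-[(4R)-4-{[tert-butyl(dimethyl)silyl]oxy}-2,6,6-trimethylcyclohex-1-en-1-yl]-3-({[tert-butyl(dimethyl)silyl]oxy}methyl)but-3-en-2-one | C=C(CO[Si](C)(C)C(C)(C)C)C(=O)CC1=C(C)C[C@@H](O[Si](C)(C)C(C)(C)C)CC1(C)C
F5 | step 4 | (4S)-4-{[tert-butyl(dimethyl)silyl]oxy}-6-hydroxy-2,2-dimethylheptanenitrile | CC(O)C[C@@H](O[Si](C)(C)C(C)(C)C)CC(C)(C)C#N
F6 | step 4 | (4S)-4-{[tert-butyl(dimethyl)silyl]oxy}-6-iodo-2,2-dimethylheptanenitrile | CC(I)C[C@@H](O[Si](C)(C)C(C)(C)C)CC(C)(C)C#N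
F7 | step 14 | ethyl (2E,4E)-5-[(1R,4S)-4-hydroxy-2,6,6-trimethylcyclohex-2-en-1-yl]-3-methylpenta-2,4-dienoate | CC1=C[C@@H](O)CC(C)(C)[C@H]1/C=C/C(C)=C/C(=O)OCC
F8 | step 14 | ethyl (2E,4E)-3-methyl-5-[(1R,4R)-4-(4-nitrobenzoyloxy)-2,6,6-trimethylcyclohex-2-en-1-yl]penta-2,4-dienoate | CC1=C[C@H](OC(=O)c2ccc(cc2)[N+](=O)[O-])CC(C)(C)[C@H]1/C=C/C(C)=C/C(=O)OCC
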